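## Retrosynthetic overview

1. Target 16 ⇐ bis-TBS ether 15 by fluoride desilylation.
2. The furanone ring of 15 is the only ring made (both benzene rings are bought); it comes from intramolecular aldol condensation of the α-(methoxyacetoxy) β-keto ester 12, closing C3=C4.
3. 12 ⇐ racemic β-keto ester 9 + methoxyacetic acid 10, by a catalytic enantioselective oxidative C–O coupling that makes the ring O–C2 bond and the only stereocentre (R).
4. 9 ⇐ bis-silylation of 8 ⇐ reductive Knoevenagel union of aldehyde 3 and β-keto ester 6.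
5. 3 ⇐ 4-hydroxybenzaldehyde 1 + prenyl bromide 2; 6 ⇐ 4′-hydroxyacetophenone 4 + dimethyl carbonate 5.

Assumption: the sense of induction in step 5 cannot be predicted with certainty; the (S,S)-ligand is written, and its commercial mirror image is used instead if it proves to give the (S)-product.

Abbreviations: TBS = tert-butyldimethylsilyl; prenyl = 3-methylbut-2-en-1-yl; Ph-box = 2,2′-(propane-2,2-diyl)bis(4-phenyl-4,5-dihydrooxazole).

## Route

Step 1
Reactants: 1 4-hydroxybenzaldehyde; 2 prenyl bromide (1-bromo-3-methylbut-2-ene)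
Product: 3 4-hydroxy-3-(3-methylbut-2-en-1-yl)benzaldehyde
Conditions: KOH (1.1 eq), H2O, rt, 24 h
Reagents that add atoms: none
Why: Ambident phenoxide ortho-C-alkylation: in water the oxygen is hydrogen-bonded, so the allylic bromide is taken by the ortho carbon (para is blocked) and the dienone re-aromatises; modest yield is accepted on very cheap materials, and no stereocentre is formed.

Step 2
Reactants: 4 4′-hydroxyacetophenone; 5 dimethyl carbonate
Product: 6 methyl 3-(4-hydroxyphenyl)-3-oxopropanoate
Conditions: NaH (3.5 eq), 5 (4 eq), THF, reflux; then aq HCl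
Reagents that add atoms: none
Why: Crossed Claisen condensation of the ketone enolate with dimethyl carbonate, driven by irreversible deprotonation of the product β-keto ester; the phenoxide formed first is a spectator and is re-protonated on work-up.

Step 3
Reactants: 3 4-hydroxy-3-prenylbenzaldehyde; 6 methyl 3-(4-hydroxyphenyl)-3-oxopropanoate
Product: 8 racemic methyl 2-[[4-hydroxy-3-(3-methylbut-2-en-1-yl)phenyl]methyl]-3-(4-hydroxyphenyl)-3-oxopropanoate, via Knoevenagel adduct 7 (not isolated)
Conditions: L-proline (20 mol%), Hantzsch ester (diethyl 2,6-dimethyl-1,4-dihydropyridine-3,5-dicarboxylate, 1.1 eq), MeOH, 40 °C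
Reagents that add atoms: none
Why: Three-component reductive alkylation (proline-catalysed Knoevenagel condensation, then transfer hydrogenation of the doubly activated alkene 7 by the Hantzsch ester), which tolerates free phenols and leaves the prenyl alkene and the ketone alone; the new centre is deliberately racemic because step 5 planarises it.

Step 4
Reactants: 8 racemic bis-phenol β-keto ester
Product: 9 racemic methyl 2-[[4-(TBS-oxy)-3-(3-methylbut-2-en-1-yl)phenyl]methyl]-3-[4-(TBS-oxy)phenyl]-3-oxopropanoate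
Conditions: TBSCl (2.4 eq), imidazole (5 eq), DMF, 0 °C → rt
Reagents that add atoms: tert-butyldimethylsilyl chloride (TBSCl), CC(C)(C)[Si](C)(C)Cl
Why: Standard imidazole-mediated silylation of both phenols in one operation; it blocks phenol oxidation by trivalent iodine in step 5 and phenoxide formation in step 6, and the mostly ketonic α-substituted β-keto ester is not silylated.

Step 5
Reactants: 9 racemic bis-TBS β-keto ester; 10 methoxyacetic acid
Product: 12 methyl (2R)-2-[[4-(TBS-oxy)-3-(3-methylbut-2-en-1-yl)phenyl]methyl]-2-(2-methoxyacetoxy)-3-[4-(TBS-oxy)phenyl]-3-oxopropanoate, via bis(methoxyacetoxy)iodobenzene 11 (not isolated)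
Conditions: PhI(OAc)2 (1.3 eq), 10 (2.8 eq), PhCl, 45 °C, 20 mbar (AcOH stripped); then 9, Cu(OTf)2 (10 mol%), (S,S)-Ph-box (11 mol%), 4 Å MS, CH2Cl2, −20 °C
Reagents that add atoms: none
Why: Proposed new method: catalytic enantioselective α-acyloxylation of an acyclic α-substituted β-keto ester by acyloxy transfer from a bis(acyloxy)iodoarene: the Cu(box) carboxylate deprotonates chelated 9 to a square-planar copper enolate with one face screened by a ligand phenyl group, and because both carbonyl oxygens are held by copper the trivalent iodine of 11 is engaged through carbon on the open face; the resulting α-iodanyl keto ester can neither enolise nor ionise between two carbonyls, so it collapses by stereospecific carboxylate ligand coupling with loss of PhI and the face selection is carried into the new C–O bond at the (R) quaternary centre; the product has no α-hydrogen (no racemisation, no over-oxidation) and no peracid is present (prenyl alkene and aryl silyl ethers spared); the closest known reactions are the racemic α-acetoxylation of 2-substituted 1,3-dicarbonyls by PhI(OAc)2 and the chiral-Lewis-acid-catalysed enantioselective α-chlorination, α-azidation and α-amination of β-keto esters by hypervalent iodine or nitrogen electrophiles.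

Step 6
Reactants: 12 (R)-α-(methoxyacetoxy) β-keto ester
Product: 15 methyl (2R)-2-[[4-(TBS-oxy)-3-(3-methylbut-2-en-1-yl)phenyl]methyl]-3-[4-(TBS-oxy)phenyl]-4-methoxy-5-oxo-2,5-dihydrofuran-2-carboxylate, via lithium aldolate 13 (not isolated), via tertiary mesylate 14 (not isolated)
Conditions: LiN(SiMe3)2 (1.1 eq), THF, −78 °C; then MsCl (1.5 eq), Et3N (3 eq), −78 → 0 °C
Reagents that add atoms: none
Why: Intramolecular aldol condensation: the methoxyacetate CH2 is the only enolisable position and its lithium enolate adds 5-exo to the neighbouring aryl ketone faster than to the methyl ester at −78 °C; cold mesylation traps aldolate 13 before retro-aldol or Dieckmann equilibration, and the tertiary benzylic mesylate 14 eliminates to the conjugated butenolide, while the quaternary stereocentre carries no hydrogen and is untouched.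

Step 7
Reactants: 15 bis-TBS butenolide
Product: 16 methyl (2R)-2-[[4-hydroxy-3-(3-methylbut-2-en-1-yl)phenyl]methyl]-3-(4-hydroxyphenyl)-4-methoxy-5-oxo-2,5-dihydrofuran-2-carboxylate (target)
Conditions: Bu4NF (2.4 eq), AcOH (2.6 eq), THF, 0 °C
Reagents that add atoms: none
Why: Fluoride cleavage of aryl silyl ethers, buffered by AcOH so that the lactone, the methyl ester, the enol methyl ether and the acid-sensitive ortho-prenyl phenol survive; the stereocentre is not involved.

## Compound list

1 | 4-hydroxybenzaldehyde | O=Cc1ccc(O)cc1 | starting material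
2 | prenyl bromide (1-bromo-3-methylbut-2-ene) | CC(C)=CCBr | starting material
3 | 4-hydroxy-3-(3-methylbut-2-en-1-yl)benzaldehyde | O=Cc1ccc(O)c(CC=C(C)C)c1 | intermediate
4 | 4′-hydroxyacetophenone | CC(=O)c1ccc(O)cc1 | starting material
5 | dimethyl carbonate | COC(=O)OC | starting material
6 | methyl 3-(4-hydroxyphenyl)-3-oxopropanoate | COC(=O)CC(=O)c1ccc(O)cc1 | intermediate
7 | methyl 2-(4-hydroxybenzoyl)-3-[4-hydroxy-3-(3-methylbut-2-en-1-yl)phenyl]prop-2-enoate (E/Z mixture) | COC(=O)C(=Cc1ccc(O)c(CC=C(C)C)c1)C(=O)c1ccc(O)cc1 | intermediate (not isolated)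
8 | racemic methyl 2-[[4-hydroxy-3-(3-methylbut-2-en-1-yl)phenyl]methyl]-3-(4-hydroxyphenyl)-3-oxopropanoate | COC(=O)C(Cc1ccc(O)c(CC=C(C)C)c1)C(=O)c1ccc(O)cc1 | intermediate
9 | racemic methyl 2-[[4-(tert-butyldimethylsilyloxy)-3-(3-methylbut-2-en-1-yl)phenyl]methyl]-3-[4-(tert-butyldimethylsilyloxy)phenyl]-3-oxopropanoate | COC(=O)C(Cc1ccc(O[Si](C)(C)C(C)(C)C)c(CC=C(C)C)c1)C(=O)c1ccc(O[Si](C)(C)C(C)(C)C)cc1 | intermediate
10 | methoxyacetic acid | COCC(=O)O | starting material
11 | bis(methoxyacetoxy)iodobenzene | COCC(=O)O[I](OC(=O)COC)c1ccccc1 | intermediate (not isolated)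
12 | methyl (2R)-2-[[4-(tert-butyldimethylsilyloxy)-3-(3-methylbut-2-en-1-yl)phenyl]methyl]-2-(2-methoxyacetoxy)-3-[4-(tert-butyldimethylsilyloxy)phenyl]-3-oxopropanoate | COC(=O)[C@](Cc1ccc(O[Si](C)(C)C(C)(C)C)c(CC=C(C)C)c1)(OC(=O)COC)C(=O)c1ccc(O[Si](C)(C)C(C)(C)C)cc1 | intermediate
13 | lithium alkoxide of methyl (2R)-2-[[4-(tert-butyldimethylsilyloxy)-3-(3-methylbut-2-en-1-yl)phenyl]methyl]-3-[4-(tert-butyldimethylsilyloxy)phenyl]-3-hydroxy-4-methoxy-5-oxooxolane-2-carboxylate (diastereomer mixture at C3 and C4) | [Li+].COC(=O)[C@]1(Cc2ccc(O[Si](C)(C)C(C)(C)C)c(CC=C(C)C)c2)OC(=O)C(OC)C1([O-])c1ccc(O[Si](C)(C)C(C)(C)C)cc1 | intermediate (not isolated)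
14 | methyl (2R)-2-[[4-(tert-butyldimethylsilyloxy)-3-(3-methylbut-2-en-1-yl)phenyl]methyl]-3-[4-(tert-butyldimethylsilyloxy)phenyl]-4-methoxy-3-(methylsulfonyloxy)-5-oxooxolane-2-carboxylate (diastereomer mixture at C3 and C4) | COC(=O)[C@]1(Cc2ccc(O[Si](C)(C)C(C)(C)C)c(CC=C(C)C)c2)OC(=O)C(OC)C1(OS(C)(=O)=O)c1ccc(O[Si](C)(C)C(C)(C)C)cc1 | intermediate (not isolated)
15 | methyl (2R)-2-[[4-(tert-butyldimethylsilyloxy)-3-(3-methylbut-2-en-1-yl)phenyl]methyl]-3-[4-(tert-butyldimethylsilyloxy)phenyl]-4-methoxy-5-oxo-2,5-dihydrofuran-2-carboxylate | COC(=O)[C@]1(Cc2ccc(O[Si](C)(C)C(C)(C)C)c(CC=C(C)C)c2)OC(=O)C(OC)=C1c1ccc(O[Si](C)(C)C(C)(C)C)cc1 | intermediate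
16 | methyl (2R)-2-[[4-hydroxy-3-(3-methylbut-2-en-1-yl)phenyl]methyl]-3-(4-hydroxyphenyl)-4-methoxy-5-oxo-2,5-dihydrofuran-2-carboxylate | COC(=O)[C@]1(Cc2ccc(O)c(CC=C(C)C)c2)OC(=O)C(OC)=C1c1ccc(O)cc1 | target

## Step count and risks

Total steps: 7 (steps 1 and 2 run in parallel). Longest linear sequence: 6 (steps 1, 3, 4, 5, 6, 7).

Three steps most likely to fail:

**Step 5 (the proposed new C–O coupling).** Risks: reaction through an oxygen-bound iodine enolate could erode the ee; residual acetate could be transferred; carboxylate could slow copper turnover. The fallback uses known chemistry, sets out from 9 and comes back at 12. Compound 9 is hydroxylated by the established chiral-Lewis-acid enolate oxidation with an electrophilic N-sulfonyloxaziridine, which does not touch the prenyl alkene. Conditions: TiCl2(TADDOLato) (5 mol%; TADDOLato = trans-2,2-dimethyl-α,α,α′,α′-tetra(1-naphthyl)-1,3-dioxolane-4,5-dimethanolate, antipode chosen for the R product), 2-(phenylsulfonyl)-3-(4-nitrophenyl)oxaziridine, CH2Cl2, rt. This gives methyl (2R)-2-[[4-(TBS-oxy)-3-prenylphenyl]methyl]-2-hydroxy-3-[4-(TBS-oxy)phenyl]-3-oxopropanoate F1. The hindered tertiary alcohol is then acylated through methoxyketene (methoxyacetyl chloride, Et3N, DMAP, CH2Cl2, 0 °C) to give 12. The cost is one extra step.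

**Step 6 (aldol condensation).** Risks: retro-aldol followed by Dieckmann attack on the methyl ester (a tetronic acid sink), or loss of methoxyketene from the ester enolate. The fallback sets out from 12 and comes back at 15, replacing the basic lithium enolate by a neutral silyl enolate and Lewis-acid activation. Soft enolisation (Me3SiOTf, Et3N, CH2Cl2, 0 °C) gives the O-trimethylsilyl ketene acetal of the methoxyacetate F2. TiCl4 (CH2Cl2, −78 °C) chelates the ketone together with the neighbouring methyl ester and drives an intramolecular Mukaiyama aldol addition; a silyl ketene acetal cannot attack the ester. Work-up gives methyl (2R)-2-[[4-(TBS-oxy)-3-prenylphenyl]methyl]-3-[4-(TBS-oxy)phenyl]-3-hydroxy-4-methoxy-5-oxooxolane-2-carboxylate F3. SOCl2/pyridine (0 °C) dehydrates this to 15.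

**Step 1 (ortho-C-prenylation).** Risks: O-alkylation and double alkylation, so low yield. The fallback sets out from 1 and comes back at 3, placing the prenyl group by a sigmatropic shift instead of a direct alkylation. Copper-catalysed O-alkylation (3-chloro-3-methylbut-1-yne, DBU, CuCl2 cat., MeCN, 0 °C) gives 4-[(2-methylbut-3-yn-2-yl)oxy]benzaldehyde F4. Semihydrogenation (H2, Pd on CaCO3 poisoned by Pb(OAc)2, quinoline, EtOAc) gives 4-[(2-methylbut-3-en-2-yl)oxy]benzaldehyde F5. Heating (N,N-diethylaniline, 140 °C) effects the aromatic Claisen [3,3] rearrangement to the ortho position (para is blocked) and gives 3 with the linear prenyl group.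

## Further compounds

F1 | step 5 | methyl (2R)-2-[[4-(tert-butyldimethylsilyloxy)-3-(3-methylbut-2-en-1-yl)phenyl]methyl]-2-hydroxy-3-[4-(tert-butyldimethylsilyloxy)phenyl]-3-oxopropanoate | COC(=O)[C@](Cc1ccc(O[Si](C)(C)C(C)(C)C)c(CC=C(C)C)c1)(O)C(=O)c1ccc(O[Si](C)(C)C(C)(C)C)cc1
F2 | step 6 | O-trimethylsilyl ketene acetal of the methoxyacetate of 12 | COC(=O)[C@](Cc1ccc(O[Si](C)(C)C(C)(C)C)c(CC=C(C)C)c1)(OC(O[Si](C)(C)C)=COC)C(=O)c1ccc(O[Si](C)(C)C(C)(C)C)cc1
F3 | step 6 | methyl (2R)-2-[[4-(tert-butyldimethylsilyloxy)-3-(3-methylbut-2-en-1-yl)phenyl]methyl]-3-[4-(tert-butyldimethylsilyloxy)phenyl]-3-hydroxy-4-methoxy-5-oxooxolane-2-carboxylate | COC(=O)[C@]1(Cc2ccc(O[Si](C)(C)C(C)(C)C)c(CC=C(C)C)c2)OC(=O)C(OC)C1(O)c1ccc(O[Si](C)(C)C(C)(C)C)cc1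
F4 | step 1 | 4-[(2-methylbut-3-yn-2-yl)oxy]benzaldehyde | O=Cc1ccc(OC(C)(C)C#C)cc1
F5 | step 1 | 4-[(2-methylbut-3-en-2-yl)oxy]benzaldehyde | O=Cc1ccc(OC(C)(C)C=C)cc1
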